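**Retrosynthetic overview**

1. Target 37 comes from the tetracyclic cis-8,9-diol 25 by lactone α-methylenation, cyclic-sulfate inversion at C8 with (S)-2-methylbutanoate, loss of methanol from the C14 acetal (C10=C14 enol ether), 9-O-acetylation and 15-O-desilylation.
2. The strategy rests on C8 and C9: adjacent oxygen-bearing carbons of the cycloheptane C1–C5–C6–C7–C8–C9–C10, C8 hanging on the γ-lactone ring (O6–C6–C7–C11–C12) and C9 on the oxabicycle (pyran O–C4–C5–C1–C10–C14 bridged by C2–C3). Cutting C8–C9 gives dialdehyde 24, closed by a SmI2 pinacol coupling.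
3. 24 comes from the C6 aldehyde 16 (2-oxabicyclo[3.2.1]octane methyl acetal) by an oxazolidinone syn-aldol/lactonisation that forms C6–C7 and the lactone ring.
4. 16 comes from the cis-bicyclo[3.3.0]octene 13 by ozonolysis of a temporary ring C5–C6=C14–C10–C1 that holds C6 and C9 on one face; 13 comes from enyne 8 (Pauson–Khand), and 8 from epoxy alcohol 4 (asymmetric epoxidation).
5. Ring order: cyclopentane (with a temporary cyclopentenone ring), pyran acetal, γ-lactone, cycloheptane (key step), enol ether last.

Key step: step 19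

Remark: guaiane numbering is used for all intermediates, and the C14 lactol/acetal epimers (and the ozonide and Mannich-base diastereomers) are carried as mixtures because these centres are lost later.

**Route**

Step 1
Reactants: 1 prop-2-yn-1-ol; 2 but-3-en-1-ylmagnesium bromide
Product: 3 2-methylidenehex-5-en-1-ol
Conditions: 2 (2.5 equiv), CuI (10 mol%), Et2O/THF, −10 °C to rt; aq NH4Cl
Reagents that add atoms: none
Why: Copper-catalysed carbomagnesiation of the propargylic magnesium alkoxide should place the butenyl group on the internal alkyne carbon (chelated alkenylmagnesium alkoxide) and give the 2-substituted allylic alcohol after protonation; no stereocentre is formed.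

Step 2
Reactants: 3 2-methylidenehex-5-en-1-ol
Product: 4 (S)-[2-(but-3-en-1-yl)oxiran-2-yl]methanol
Conditions: Ti(OiPr)4 (10 mol%), L-(+)-diethyl tartrate (12 mol%), t-BuOOH, 4 Å sieves, CH2Cl2, −20 °C
Reagents that add atoms: tert-butyl hydroperoxide, CC(C)(C)OO
Why: Katsuki–Sharpless asymmetric epoxidation acts only on the allylic-alcohol alkene, and the L-(+)-tartrate complex should deliver oxygen to the face that gives the (S)-epoxy alcohol (the sense known for 2-substituted allyl alcohols), which sets the quaternary C4.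

Step 3
Reactants: 4 (S)-[2-(but-3-en-1-yl)oxiran-2-yl]methanol
Product: 5 (R)-2-(but-3-en-1-yl)oxirane-2-carbaldehyde
Conditions: Dess–Martin periodinane, NaHCO3, CH2Cl2, 0 °C to rt
Reagents that add atoms: none
Why: Dess–Martin oxidation of the primary alcohol under buffered conditions should leave the epoxide intact; the α-carbon is quaternary and cannot epimerise.

Step 4
Reactants: 5 (R)-2-(but-3-en-1-yl)oxirane-2-carbaldehyde
Product: 6 (S)-2-(but-3-en-1-yl)-2-ethynyloxirane
Conditions: dimethyl (1-diazo-2-oxopropyl)phosphonate, K2CO3, MeOH, 0 °C to rt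
Reagents that add atoms: dimethyl (1-diazo-2-oxopropyl)phosphonate, CC(=O)C(=[N+]=[N-])P(=O)(OC)OC
Why: Seyferth–Gilbert homologation in the Ohira–Bestmann form (deacylation, olefination, loss of N2 and 1,2-shift of the alkylidene carbene) should convert the aldehyde into the terminal alkyne without touching the quaternary centre.

Step 5
Reactants: 6 (S)-2-(but-3-en-1-yl)-2-ethynyloxirane
Product: 7 (S)-2-ethynylhex-5-ene-1,2-diol
Conditions: KOH, DMSO/H2O, 60 °C
Reagents that add atoms: water, O
Why: SN2 opening of the 2,2-disubstituted epoxide by hydroxide at the unsubstituted CH2 terminus leaves the C4–O bond untouched (retention at C4); acid is avoided so that no propargylic cation can form.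

Step 6
Reactants: 7 (S)-2-ethynylhex-5-ene-1,2-diol
Product: 8 (S)-1-[(tert-butyldimethylsilyl)oxy]-2-ethynylhex-5-en-2-ol
Conditions: TBSCl, imidazole, CH2Cl2, 0 °C
Reagents that add atoms: tert-butyldimethylsilyl chloride, CC(C)(C)[Si](C)(C)Cl
Why: Silyl ether formation should be selective for the primary hydroxyl (C15) over the hindered tertiary propargylic one.

Step 7
Reactants: 8 (S)-1-[(tert-butyldimethylsilyl)oxy]-2-ethynylhex-5-en-2-ol
Product: 9 (4S,6aS)-4-hydroxy-4-{[(tert-butyldimethylsilyl)oxy]methyl}-4,5,6,6a-tetrahydropentalen-2(1H)-one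
Conditions: Co2(CO)8 (10 mol%), tetramethylthiourea (60 mol%), CO (1 atm), toluene, 70 °C
Reagents that add atoms: carbon monoxide, [C-]#[O+]
Why: Intramolecular Pauson–Khand [2+2+1] cycloaddition of the 1,6-enyne, helped by the geminally disubstituted propargylic carbon, should set the ring-fusion centre C1 with H-1 syn to the larger CH2OTBS group, which takes the convex position in the cobaltacycle while the small hydroxyl stays on the concave face.

Step 8
Reactants: 9 (4S,6aS)-4-hydroxy-4-{[(tert-butyldimethylsilyl)oxy]methyl}-4,5,6,6a-tetrahydropentalen-2(1H)-one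
Product: 10 1-[(benzyloxy)methyl] derivative of 9 with CH2OBn syn to H-6a
Conditions: LiN(iPr)2 (2.2 equiv), THF, −78 °C; BnOCH2Cl (1.05 equiv), −78 to −40 °C
Reagents that add atoms: benzyl chloromethyl ether, ClCOCc1ccccc1
Why: Kinetic α′-enolate alkylation of the cross-conjugated enone (formed beside the hindered tertiary lithium alkoxide, which should be alkylated far more slowly) should occur on the convex face of the bicycle, which puts C9 on C10 syn to H-1.

Step 9
Reactants: 10 1-[(benzyloxy)methyl] derivative of 9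
Product: 11 cis-fused 1-[(benzyloxy)methyl]-4-hydroxy-4-{[(tert-butyldimethylsilyl)oxy]methyl}hexahydropentalen-2(1H)-one
Conditions: H2 (1 atm), Pd/C, pyridine (0.5 equiv), EtOAc, rt
Reagents that add atoms: none
Why: Heterogeneous catalytic hydrogenation of the enone C=C from the convex face gives the cis ring fusion (the only unstrained bicyclo[3.3.0]octane), so H-5 ends syn to H-1; pyridine suppresses benzyl ether hydrogenolysis.

Step 10
Reactants: 11 cis-fused hexahydropentalen-2(1H)-one
Product: 12 enol triflate of 11 with the double bond between C14 and C6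
Conditions: LiN(iPr)2 (2.2 equiv), THF, −78 °C; N-(5-chloropyridin-2-yl)bis(trifluoromethanesulfonyl)imide, −78 to −20 °C
Reagents that add atoms: N-(5-chloropyridin-2-yl)bis(trifluoromethanesulfonyl)imide, O=S(=O)(N(c1ccc(Cl)cn1)S(=O)(=O)C(F)(F)F)C(F)(F)F
Why: Kinetic deprotonation should take place at the unhindered C6 methylene (the other α-carbon, C10, is tertiary) and O-sulfonylation of that enolate gives the enol triflate regioselectively.

Step 11
Reactants: 12 enol triflate
Product: 13 cis-1-[(benzyloxy)methyl]-4-{[(tert-butyldimethylsilyl)oxy]methyl}-1,3a,4,5,6,6a-hexahydropentalen-4-ol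
Conditions: Pd(OAc)2 (5 mol%), PPh3 (10 mol%), HCO2H, n-Bu3N, DMF, 60 °C
Reagents that add atoms: none
Why: Palladium-catalysed formate reduction of the alkenyl triflate replaces OTf by H without moving the C6=C14 double bond.

Step 12
Reactants: 13 cis-hexahydropentalen-4-ol
Product: 15 4-[(benzyloxy)methyl]-3-hydroxy-1-{[(tert-butyldimethylsilyl)oxy]methyl}-2-oxabicyclo[3.2.1]octane-8-carbaldehyde, via ozonide 14 (not isolated)
Conditions: O3, CH2Cl2, −78 °C; PPh3, −78 °C to rt
Reagents that add atoms: ozone, [O-][O+]=O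
Why: Ozonolysis with phosphine reduction cleaves the temporary cyclopentene into the C6 and C14 aldehydes; only the C14 aldehyde can reach the tertiary C4 hydroxyl (six-membered bridged lactol), so C6 stays a free aldehyde held syn to C9 by the former ring, and the lactol carbon is the only new, uncontrolled centre.

Step 13
Reactants: 15 lactol aldehyde
Product: 16 4-[(benzyloxy)methyl]-3-methoxy-1-{[(tert-butyldimethylsilyl)oxy]methyl}-2-oxabicyclo[3.2.1]octane-8-carbaldehyde (CHO on C8 over the O2–C3–C4 bridge; CH2OBn on C4 syn to C8)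
Conditions: MeOTf, 2,6-di-tert-butyl-4-methylpyridine, CH2Cl2, 0 °C to rt
Reagents that add atoms: methyl trifluoromethanesulfonate, COS(=O)(=O)C(F)(F)F
Why: O-Methylation of the hemiacetal hydroxyl under non-acidic conditions should fix the cyclic methyl acetal kinetically without acetalising or enolising the C6 aldehyde; the configuration at C14 is inconsequential.

Step 14
Reactants: 17 (S)-4-benzyl-1,3-oxazolidin-2-one; 18 methyl 4-chloro-4-oxobutanoate
Product: 19 methyl 4-[(4S)-4-benzyl-2-oxo-1,3-oxazolidin-3-yl]-4-oxobutanoate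
Conditions: n-BuLi, THF, −78 °C; then 18, −78 to 0 °C
Reagents that add atoms: none
Why: N-Acylation of the lithiated oxazolidinone by the acid chloride; the auxiliary stereocentre is untouched.

Step 15
Reactants: 16 methyl acetal aldehyde; 19 methyl 4-[(4S)-4-benzyl-2-oxo-1,3-oxazolidin-3-yl]-4-oxobutanoate
Product: 21 trans-γ-lactone (6,12-olide) with C6 on C5 of the oxabicycle and C8 as the N-acyl (S)-4-benzyloxazolidinone on C7, via syn-aldol adduct 20 (not isolated)
Conditions: 19, n-Bu2BOTf, i-Pr2NEt, CH2Cl2, −78 to 0 °C; 16, −78 to 0 °C; pH 7 buffer, MeOH, H2O2, 0 °C; Et3N (cat.), CH2Cl2, rt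
Reagents that add atoms: none
Why: Oxazolidinone-directed boron syn-aldol reaction (Evans aldol, Z-enolate, chair transition state, aldehyde on the enolate face away from the benzyl group) should set C7 and C6 under auxiliary control, and the C6 hydroxyl then closes on the C12 methyl ester to give the trans-4,5-disubstituted γ-lactone.

Step 16
Reactants: 21 lactone imide
Product: 22 trans-γ-lactone with C8 as CH2OH and C9 as CH2OBn
Conditions: NaBH4, THF/H2O, 0 °C to rt
Reagents that add atoms: none
Why: Borohydride reduction of the activated exocyclic imide carbonyl to the primary alcohol releases the auxiliary and should spare the much less electrophilic γ-lactone and the acetal.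

Step 17
Reactants: 22 hydroxymethyl lactone benzyl ether
Product: 23 8,9-diol (C8 and C9 both CH2OH)
Conditions: H2 (1 atm), Pd/C, EtOAc, rt
Reagents that add atoms: none
Why: Catalytic hydrogenolysis of the benzyl ether; no alkene is left in the molecule, and the silyl ether, acetal and lactone are inert.

Step 18
Reactants: 23 8,9-diol
Product: 24 dialdehyde: trans-lactone with the C7 formyl group (C8) joined at C5–C6 to the methyl-acetal oxabicycle with the C10 formyl group (C9)
Conditions: Dess–Martin periodinane (3 equiv), NaHCO3, CH2Cl2, 0 °C to rt; filtered through a short pad and used at once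
Reagents that add atoms: none
Why: Buffered Dess–Martin oxidation of both primary alcohols avoids the base that would epimerise C7 or C10 or eliminate the β-oxygens.

Step 19
Reactants: 24 dialdehyde
Product: 25 tetracyclic cis-8,9-diol, 8-epi relative to the target (both hydroxyls on the face of H-7 and H-10)
Conditions: SmI2 (3 equiv), THF (0.005 M), −78 to −30 °C; aq NH4Cl
Reagents that add atoms: none
Why: Two single-electron transfers from SmI2 (divalent samarium) turn the C8 and C9 aldehydes into samarium ketyls, whose carbon–carbon coupling gives the 1,2-diolate; the closest known reaction type is the SmI2 pinacol cyclisation of dialdehydes to cyclic cis-1,2-diols. The ring closed is the cycloheptane C1–C5–C6–C7–C8–C9–C10, by joining the two ends of a 1,7-dicarbonyl chain (ketyl–ketyl coupling, or 7-exo addition of one ketyl to the samarium-bound second aldehyde). C8 and C9 are set together: bridging of both oxygens by samarium keeps them on one face (cis diol), and that face should be the one anti to the C7–C11 and C10–C14 bonds, the convex face carrying H-7 and H-10, which gives C9 as in the target and C8 as its epimer. The step needs intramolecular coupling to beat intermolecular coupling and simple reduction, which high dilution and the syn placement of C6 and C9 on the rigid oxabicycle (the two formyl carbons are held within reach) should secure. It also needs the aldehydes to survive: both are aliphatic with no leaving group on the α-carbon, the β-oxygens (lactone O6, C14 acetal) are not expelled from ketyls, and the neutral medium should not epimerise C7 or C10.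

Step 20
Reactants: 25 tetracyclic cis-8,9-diol
Product: 28 α-methylene lactone cis-8,9-diol (C11=C13), via Mannich base 26 (not isolated), via methiodide 27 (not isolated)
Conditions: LiN(iPr)2 (3.5 equiv), THF, −78 °C; CH2=NMe2 I, −78 to 0 °C; MeI, MeOH, rt; aq NaHCO3/CH2Cl2, rt
Reagents that add atoms: dimethylmethyleneiminium iodide, C=[N+](C)C.[I-]
Why: Mannich α-methylenation: the lactone enolate (formed after deprotonation of the two hydroxyls, before any ester is present) adds to the iminium salt, and N-methylation followed by mild-base elimination of trimethylamine gives the exocyclic alkene; no stereocentre is created.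

Step 21
Reactants: 28 α-methylene lactone cis-8,9-diol
Product: 30 8,9-cyclic sulfate, via cyclic sulfite 29 (not isolated)
Conditions: SOCl2, Et3N, CH2Cl2, 0 °C; then RuCl3 (1 mol%), NaIO4, MeCN/H2O, 0 °C
Reagents that add atoms: thionyl chloride, O=S(Cl)Cl; sodium periodate, [Na+].[O-]I(=O)(=O)=O
Why: Two-stage cyclic sulfate synthesis (sulfite formation, ruthenium-catalysed oxidation); the sulfite oxidation should be much faster than attack of RuO4 on the electron-poor methylene lactone, and both C–O bonds are retained.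

Step 22
Reactants: 30 8,9-cyclic sulfate; 31 (S)-2-methylbutanoic acid
Product: 33 8-O-[(S)-2-methylbutanoyl] 9-alcohol with inverted C8 (methyl acetal, 15-O-TBS), via caesium sulfate monoester 32 (not isolated)
Conditions: 31, Cs2CO3, DMF, 50 °C; then H2SO4 (cat.), H2O (2 equiv), THF, rt
Reagents that add atoms: none
Why: SN2 opening of the cyclic sulfate by the carboxylate should occur at C8, the carbon remote from the congested oxabicycle junction, with inversion (O8 now anti to O9), and mild acid then hydrolyses only the C9 alkyl sulfate with retention; the weakly basic carboxylate should not epimerise the (S)-2-methylbutanoyl centre.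

Step 23
Reactants: 33 8-ester 9-alcohol methyl acetal
Product: 35 C10=C14 enol ether with free 9-OH, via trimethylsilyl ether 34 (not isolated)
Conditions: TMSOTf (2.5 equiv), i-Pr2NEt, CH2Cl2, −78 to −20 °C; then n-Bu4NF, AcOH, THF, 0 °C
Reagents that add atoms: none
Why: Silyl-triflate ionisation of the acetal methoxy group and removal of H-10 from the oxocarbenium ion by the amine (acetal-to-enol-ether elimination) give the dihydropyran; the C9 hydroxyl is masked in the flask as a poorly leaving silyl ether so that no allylic ionisation can follow, and buffered fluoride then frees only that secondary trimethylsilyl ether.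

Step 24
Reactants: 35 enol ether 9-alcohol
Product: 36 15-O-TBS ether of the target (8-ester, 9-acetate)
Conditions: Ac2O, pyridine, DMAP (cat.), CH2Cl2, 0 °C to rt
Reagents that add atoms: acetic anhydride, CC(=O)OC(C)=O
Why: Base-mediated O-acylation of the secondary allylic alcohol with retention; the enol ether and the methylene lactone are stable to these non-acidic conditions.

Step 25
Reactants: 36 15-O-TBS ether of the target
Product: 37 CNP0013863.2
Conditions: HF·pyridine, pyridine, THF, 0 °C to rt
Reagents that add atoms: none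
Why: Buffered fluoride cleavage of the primary silyl ether; these weakly acidic, non-Lewis-acidic conditions should leave the allylic acetate, the enol ether and both esters intact.

**Compound list**

1 | prop-2-yn-1-ol | C#CCO | starting material
2 | but-3-en-1-ylmagnesium bromide | C=CCC[Mg]Br | starting material
3 | 2-methylidenehex-5-en-1-ol | C=CCCC(=C)CO | intermediate
4 | (S)-[2-(but-3-en-1-yl)oxiran-2-yl]methanol | OC[C@@]1(CCC=C)CO1 | intermediate
5 | (R)-2-(but-3-en-1-yl)oxirane-2-carbaldehyde | O=C[C@@]1(CCC=C)CO1 | intermediate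
6 | (S)-2-(but-3-en-1-yl)-2-ethynyloxirane | C#C[C@@]1(CCC=C)CO1 | intermediate
7 | (S)-2-ethynylhex-5-ene-1,2-diol | C#C[C@](O)(CO)CCC=C | intermediate
8 | (S)-1-[(tert-butyldimethylsilyl)oxy]-2-ethynylhex-5-en-2-ol | C#C[C@](O)(CO[Si](C)(C)C(C)(C)C)CCC=C | intermediate
9 | (4S,6aS)-4-hydroxy-4-{[(tert-butyldimethylsilyl)oxy]methyl}-4,5,6,6a-tetrahydropentalen-2(1H)-one (OH anti to H-6a) | O=C1C=C2[C@](O)(CO[Si](C)(C)C(C)(C)C)CC[C@H]2C1 | intermediate
10 | 1-[(benzyloxy)methyl] derivative of 9, CH2OBn on the convex face syn to H-6a | O=C1C=C2[C@](O)(CO[Si](C)(C)C(C)(C)C)CC[C@H]2[C@@H]1COCc1ccccc1 | intermediate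
11 | cis-fused 1-[(benzyloxy)methyl]-4-hydroxy-4-{[(tert-butyldimethylsilyl)oxy]methyl}hexahydropentalen-2(1H)-one (H-3a, H-6a and CH2OBn on one face, OH on the other) | O=C1C[C@H]2[C@](O)(CO[Si](C)(C)C(C)(C)C)CC[C@H]2[C@@H]1COCc1ccccc1 | intermediate
12 | 2-(trifluoromethanesulfonyloxy)-2,3-ene of 11 (enol triflate, C14=C6) | FC(F)(F)S(=O)(=O)OC1=C[C@H]2[C@](O)(CO[Si](C)(C)C(C)(C)C)CC[C@H]2[C@@H]1COCc1ccccc1 | intermediate
13 | cis-1-[(benzyloxy)methyl]-4-{[(tert-butyldimethylsilyl)oxy]methyl}-1,3a,4,5,6,6a-hexahydropentalen-4-ol | C1=C[C@H]2[C@](O)(CO[Si](C)(C)C(C)(C)C)CC[C@H]2[C@@H]1COCc1ccccc1 | intermediate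
14 | ozonide (1,2,4-trioxolane across C6 and C14) of 13 | C1(OO3)OC3[C@H]2[C@](O)(CO[Si](C)(C)C(C)(C)C)CC[C@H]2[C@@H]1COCc1ccccc1 | intermediate
15 | 4-[(benzyloxy)methyl]-3-hydroxy-1-{[(tert-butyldimethylsilyl)oxy]methyl}-2-oxabicyclo[3.2.1]octane-8-carbaldehyde (CHO over the oxygen bridge, CH2OBn syn to C8) | O=C[C@@H]1[C@H]2CC[C@]1(CO[Si](C)(C)C(C)(C)C)OC(O)[C@H]2COCc1ccccc1 | intermediate
16 | 4-[(benzyloxy)methyl]-3-methoxy-1-{[(tert-butyldimethylsilyl)oxy]methyl}-2-oxabicyclo[3.2.1]octane-8-carbaldehyde | O=C[C@@H]1[C@H]2CC[C@]1(CO[Si](C)(C)C(C)(C)C)OC(OC)[C@H]2COCc1ccccc1 | intermediate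
17 | (S)-4-benzyl-1,3-oxazolidin-2-one | O=C1OC[C@H](Cc2ccccc2)N1 | starting material
18 | methyl 4-chloro-4-oxobutanoate | COC(=O)CCC(Cl)=O | starting material
19 | methyl 4-[(4S)-4-benzyl-2-oxo-1,3-oxazolidin-3-yl]-4-oxobutanoate | COC(=O)CCC(=O)N1[C@@H](Cc2ccccc2)COC1=O | intermediate
20 | syn-aldol adduct (C6 hydroxyl, C7 bearing the imide C8 and CH2CO2Me) | COC(=O)C[C@H](C(=O)N1[C@@H](Cc2ccccc2)COC1=O)[C@H](O)[C@@H]1[C@H]2CC[C@]1(CO[Si](C)(C)C(C)(C)C)OC(OC)[C@H]2COCc1ccccc1 | intermediate
21 | trans-6,12-olide with C8 as N-acyl (S)-4-benzyloxazolidinone and 9-O-benzyl | O=C(N1[C@@H](Cc2ccccc2)COC1=O)[C@H]1CC(=O)O[C@@H]1[C@@H]1[C@H]2CC[C@]1(CO[Si](C)(C)C(C)(C)C)OC(OC)[C@H]2COCc1ccccc1 | intermediate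
22 | trans-6,12-olide with 8-hydroxy and 9-benzyloxy (8,9-seco) | OC[C@H]1CC(=O)O[C@@H]1[C@@H]1[C@H]2CC[C@]1(CO[Si](C)(C)C(C)(C)C)OC(OC)[C@H]2COCc1ccccc1 | intermediate
23 | 8,9-seco 8,9-diol | OC[C@H]1CC(=O)O[C@@H]1[C@@H]1[C@H]2CC[C@]1(CO[Si](C)(C)C(C)(C)C)OC(OC)[C@H]2CO | intermediate
24 | 8,9-seco 8,9-dialdehyde (pinacol precursor) | O=C[C@H]1CC(=O)O[C@@H]1[C@@H]1[C@H]2CC[C@]1(CO[Si](C)(C)C(C)(C)C)OC(OC)[C@H]2C=O | intermediate
25 | tetracyclic cis-8,9-diol, 8-epi (pinacol product) | O[C@H]1[C@@H](O)[C@@H]2C(OC)O[C@@]3(CO[Si](C)(C)C(C)(C)C)CC[C@@H]2[C@H]3[C@H]4OC(=O)C[C@H]14 | intermediate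
26 | 11-(dimethylaminomethyl) lactone (Mannich base) | O[C@H]1[C@@H](O)[C@@H]2C(OC)O[C@@]3(CO[Si](C)(C)C(C)(C)C)CC[C@@H]2[C@H]3[C@H]4OC(=O)C(CN(C)C)[C@H]14 | intermediate
27 | 11-(trimethylammoniomethyl) lactone iodide | O[C@H]1[C@@H](O)[C@@H]2C(OC)O[C@@]3(CO[Si](C)(C)C(C)(C)C)CC[C@@H]2[C@H]3[C@H]4OC(=O)C(C[N+](C)(C)C)[C@H]14.[I-] | intermediate
28 | 11(13)-methylene lactone cis-8,9-diol | O[C@H]1[C@@H](O)[C@@H]2C(OC)O[C@@]3(CO[Si](C)(C)C(C)(C)C)CC[C@@H]2[C@H]3[C@H]4OC(=O)C(=C)[C@H]14 | intermediate
29 | 8,9-cyclic sulfite | O=S1O[C@H]2[C@@H](O1)[C@@H]3C(OC)O[C@@]4(CO[Si](C)(C)C(C)(C)C)CC[C@@H]3[C@H]4[C@H]5OC(=O)C(=C)[C@H]25 | intermediate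
30 | 8,9-cyclic sulfate | O=S1(=O)O[C@H]2[C@@H](O1)[C@@H]3C(OC)O[C@@]4(CO[Si](C)(C)C(C)(C)C)CC[C@@H]3[C@H]4[C@H]5OC(=O)C(=C)[C@H]25 | intermediate
31 | (S)-2-methylbutanoic acid | CC[C@H](C)C(=O)O | starting material
32 | caesium 9-sulfate of the 8-O-[(S)-2-methylbutanoyl] compound | C=C1C(=O)O[C@H]2[C@H]1[C@H](OC(=O)[C@@H](C)CC)[C@@H](OS(=O)(=O)[O-])[C@@H]1C(OC)O[C@@]3(CO[Si](C)(C)C(C)(C)C)CC[C@@H]1[C@@H]23.[Cs+] | intermediate
33 | 8-O-[(S)-2-methylbutanoyl] 9-alcohol, C14 methyl acetal, 15-O-TBS | C=C1C(=O)O[C@H]2[C@H]1[C@H](OC(=O)[C@@H](C)CC)[C@@H](O)[C@@H]1C(OC)O[C@@]3(CO[Si](C)(C)C(C)(C)C)CC[C@@H]1[C@@H]23 | intermediate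
34 | 9-O-trimethylsilyl C10=C14 enol ether | C=C1C(=O)O[C@H]2[C@H]1[C@H](OC(=O)[C@@H](C)CC)[C@@H](O[Si](C)(C)C)C1=CO[C@@]3(CO[Si](C)(C)C(C)(C)C)CC[C@@H]1[C@@H]23 | intermediate
35 | 9-hydroxy C10=C14 enol ether, 15-O-TBS | C=C1C(=O)O[C@H]2[C@H]1[C@H](OC(=O)[C@@H](C)CC)[C@@H](O)C1=CO[C@@]3(CO[Si](C)(C)C(C)(C)C)CC[C@@H]1[C@@H]23 | intermediate
36 | 15-O-TBS ether of the target | C=C1C(=O)O[C@H]2[C@H]1[C@H](OC(=O)[C@@H](C)CC)[C@@H](OC(C)=O)C1=CO[C@@]3(CO[Si](C)(C)C(C)(C)C)CC[C@@H]1[C@@H]23 | intermediate
37 | CNP0013863.2 | C=C1C(=O)O[C@H]2[C@H]1[C@H](OC(=O)[C@@H](C)CC)[C@@H](OC(C)=O)C1=CO[C@@]3(CO)CC[C@@H]1[C@@H]23 | target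

**Step count**

Total: 25 steps. Longest linear sequence: 24 steps (steps 1–13 and 15–25; step 14 is the one-step side branch to 19).

**Steps most likely to fail**

Step 19 (key step). The ring closure may lose to intermolecular coupling or to plain reduction of the aldehydes; the dialdehyde may undergo aldol closure, β-elimination or epimerisation at C7/C10 before it is reduced; the samarium alkoxides may cause acyl migration of the lactone; or the diol face may be poorly controlled. The fallback sets out from dialdehyde 24 and comes back at diol 25. Reductive carbonyl olefination with low-valent titanium (TiCl3, Zn–Cu couple, DME, reflux, slow addition; McMurry coupling) would close the same C8–C9 bond as the cis-alkene, the 8,9-didehydro tetracycle F1. Dihydroxylation with OsO4 (cat.) and N-methylmorpholine N-oxide from the open face (that of H-7 and H-10) would then give the same cis-diol 25.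

Step 7. The failure mode is poor facial selectivity at the new ring-fusion centre, since the discrimination between the hydroxyl and the CH2OTBS group on the quaternary propargylic carbon is modest with a terminal alkyne; slow cyclisation of the free propargylic alcohol is a second concern. The fallback sets out from 8 and comes back at 9. Double deprotonation (n-BuLi, 2 equiv) and Me3SiCl would give the O,C-bis(trimethylsilyl) enyne F2, and citric acid in MeOH would free the tertiary hydroxyl to the C-silyl alkynol F3. In the Pauson–Khand reaction of F3 the silyl group on the alkyne terminus clashes with whichever propargylic substituent is concave, which should enforce the hydroxyl-concave isomer and give the α-silyl enone F4. Protodesilylation (CF3CO2H, CH2Cl2, 0 °C) then returns enone 9.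

Step 22. The carboxylate may attack C9 instead of C8, may cause E2 elimination of the sulfate, or may add to the methylene lactone. The fallback sets out from 28 and comes back at 36. Trimethyl orthoacetate with pyridinium p-toluenesulfonate would give the 8,9-cyclic methyl orthoacetate F5. Brief aqueous acetic acid should open it by cleavage at the less hindered O8 to the 9-acetate 8-alcohol F6. Mitsunobu esterification of the free C8 hydroxyl with acid 31 (PPh3, diisopropyl azodicarboxylate) inverts C8 and gives the 8-(2-methylbutanoate) 9-acetate methyl acetal F7. Stoichiometric TMSOTf with i-Pr2NEt at low temperature would then eliminate methanol to give 36.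

**Further compounds**

F1 | step 19 | 8,9-didehydro tetracycle (cis-cycloheptene, C14 methyl acetal, 15-O-TBS) | C1=C[C@@H]2C(OC)O[C@@]3(CO[Si](C)(C)C(C)(C)C)CC[C@@H]2[C@H]3[C@H]4OC(=O)C[C@H]14
F2 | step 7 | (S)-O,C-bis(trimethylsilyl) derivative of 8 | C[Si](C)(C)C#C[C@](O[Si](C)(C)C)(CO[Si](C)(C)C(C)(C)C)CCC=C
F3 | step 7 | (S)-1-[(tert-butyldimethylsilyl)oxy]-2-[(trimethylsilyl)ethynyl]hex-5-en-2-ol | C[Si](C)(C)C#C[C@](O)(CO[Si](C)(C)C(C)(C)C)CCC=C
F4 | step 7 | 3-(trimethylsilyl) derivative of enone 9 | O=C1C([Si](C)(C)C)=C2[C@](O)(CO[Si](C)(C)C(C)(C)C)CC[C@H]2C1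
F5 | step 22 | 8,9-cyclic methyl orthoacetate of 28 | CC1(OC)O[C@H]2[C@@H](O1)[C@@H]3C(OC)O[C@@]4(CO[Si](C)(C)C(C)(C)C)CC[C@@H]3[C@H]4[C@H]5OC(=O)C(=C)[C@H]25
F6 | step 22 | 9-O-acetyl 8-alcohol of 28 | O[C@H]1[C@@H](OC(C)=O)[C@@H]2C(OC)O[C@@]3(CO[Si](C)(C)C(C)(C)C)CC[C@@H]2[C@H]3[C@H]4OC(=O)C(=C)[C@H]14
F7 | step 22 | 8-O-[(S)-2-methylbutanoyl] 9-O-acetyl C14 methyl acetal, 15-O-TBS | C=C1C(=O)O[C@H]2[C@H]1[C@H](OC(=O)[C@@H](C)CC)[C@@H](OC(C)=O)[C@@H]1C(OC)O[C@@]3(CO[Si](C)(C)C(C)(C)C)CC[C@@H]1[C@@H]23
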